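Everything rests on cutting both diarylmethane bridges at the bond between the benzylic CH2 on C6 or C8 of ring A and C1 of its 2-hydroxyphenyl ring. One nickel-catalysed cathodic decarboxylative arylation converts two ring A acetic acid arms, activated as N-hydroxyphthalimide esters, into both CH2–aryl bonds. The carboxyl and iodide positions dictate all regiochemistry on the fully substituted ring A and on each phenol. The precursor is the (2S)-7-methoxyflavanone-6,8-diacetic acid bis(phthalimidyl) ester with O5 masked as a MOM ether, because a free 5-OH would lactonise onto the C6 arm. C2 is set only after all hot and basic steps, by asymmetric phenyl addition to a chromone.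

Key step: step 10

Assumption: the (S)-configured atropisomeric bisphosphine is taken to place phenyl on the face of C2 that gives the (2S)-flavanone, as the quadrant model for cyclic enones predicts; the mirror-image ligand would be used if the sense proved opposite.

Design remarks:
- **O5 protection.** A free 5-OH next to the C6 arm would close to a lactol or benzofuran at the aldehyde stage and to a benzofuran-2-one at the active ester stage. Its hydrogen bond would also make C4=O easier to reduce at a cathode. O5 therefore carries a MOM group, which falls in the same final acid step as the two phenol MOM groups.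
- **Late stereocentre.** O5 of an intact flavanone can be alkylated only with bases that open ring C by retro-oxa-Michael reaction, and the Claisen step needs about 200 °C. Both operations are therefore run on an achiral chromone, before C2 exists as a stereocentre.
- **Base-free cell.** A sacrificial zinc anode replaces an amine reductant, so the electrolysis contains no base.

Step 1
Reactants: 1 5,7-dihydroxychromone (5,7-dihydroxy-4H-chromen-4-one); 2 allyl bromide
Product: 3 chromone diallyl ether 5,7-bis(allyloxy)-4H-chromen-4-one
Conditions: 2 (3 equiv), K2CO3 (4 equiv), DMF, 60 °C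
Reagents that add atoms: allyl bromide (2), C=CCBr
Why: Williamson ether synthesis in which the polar aprotic solvent and gentle heating also alkylate the hydrogen-bonded 5-OH, while the achiral chromone has no stereocentre and no chalcone pathway that carbonate could exploit.

Step 2
Reactants: 3 5,7-bis(allyloxy)-4H-chromen-4-one
Product: 4 diallyl diphenol 6,8-diallyl-5,7-dihydroxy-4H-chromen-4-one
Conditions: N,N-diethylaniline, 200 °C, Ar
Reagents that add atoms: none
Why: Twofold aromatic Claisen rearrangement in which the O5 allyl group can end only on C6 or, by a Cope relay through an occupied ortho position, on C8, and the O7 allyl group only on C6 or C8, so all pathways should converge on the single 6,8-diallyl product.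

Step 3
Reactants: 4 6,8-diallyl-5,7-dihydroxy-4H-chromen-4-one
Product: 5 monomethyl ether 6,8-diallyl-5-hydroxy-7-methoxy-4H-chromen-4-one
Conditions: MeI (1.1 equiv), K2CO3 (1.2 equiv), acetone, rt
Reagents that add atoms: methyl iodide, CI
Why: Williamson methylation that should be selective for O7, because 7-OH is the acidic vinylogous-acid phenol whereas 5-OH is held in a hydrogen bond to C4=O and is not deprotonated by limited weak base.

Step 4
Reactants: 5 6,8-diallyl-5-hydroxy-7-methoxy-4H-chromen-4-one
Product: 6 MOM ether 6,8-diallyl-7-methoxy-5-(methoxymethoxy)-4H-chromen-4-one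
Conditions: NaH (1.3 equiv), MOMCl (1.5 equiv), THF–DMF (4:1), 0 °C to rt
Reagents that add atoms: chloromethyl methyl ether (MOMCl), COCCl
Why: Williamson-type O-alkylation (MOM protection) in which the strong base needed to break the chelate is harmless because no stereocentre exists yet, and the small electrophile fits between C4=O and the C6 allyl group.

Step 5
Reactants: 6 6,8-diallyl-7-methoxy-5-(methoxymethoxy)-4H-chromen-4-one; 7 phenylboronic acid
Product: 8 diallyl flavanone (2S)-6,8-diallyl-7-methoxy-5-(methoxymethoxy)-2-phenylchroman-4-one
Conditions: [Rh(OH)(cod)]2 (1.5 mol%), (S)-MeO-F12-BIPHEP [(S)-2,2'-bis[bis(3,4,5-trifluorophenyl)phosphino]-6,6'-dimethoxy-1,1'-biphenyl] (3.3 mol%), 7 (3 equiv), CH2Cl2–H2O (10:1), rt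
Reagents that add atoms: phenylboronic acid (7), OB(O)c1ccccc1
Why: Hayashi–Miyaura asymmetric 1,4-addition, known for 5,7-dialkoxychromones, in which the phenylrhodium complex of the electron-poor C2-symmetric bisphosphine inserts C2=C3 from the face left open by the ligand quadrants and so sets C2 as (S), while the base-free room-temperature medium prevents retro-oxa-Michael erosion.

Step 6
Reactants: 8 (2S)-6,8-diallyl-7-methoxy-5-(methoxymethoxy)-2-phenylchroman-4-one
Product: 10 dialdehyde 2,2'-[(2S)-7-methoxy-5-(methoxymethoxy)-4-oxo-2-phenylchromane-6,8-diyl]diacetaldehyde, via bis-diol tetraol 9 (not isolated)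
Conditions: OsO4 (4 mol%), NaIO4 (8 equiv), 2,6-lutidine (4 equiv), 1,4-dioxane–H2O (3:1), rt
Reagents that add atoms: osmium tetroxide, O=[Os](=O)(=O)=O; sodium periodate, [Na+].[O-]I(=O)(=O)=O
Why: Lemieux–Johnson oxidation in which OsO4 should attack only the two terminal alkenes, periodate cleaves the diols, and 2,6-lutidine keeps the medium near neutral, so that over-oxidation of the arylacetaldehydes, loss of the MOM group and opening at C2 are avoided.

Step 7
Reactants: 10 2,2'-[(2S)-7-methoxy-5-(methoxymethoxy)-4-oxo-2-phenylchromane-6,8-diyl]diacetaldehyde (crude, used at once)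
Product: 11 diacid 2,2'-[(2S)-7-methoxy-5-(methoxymethoxy)-4-oxo-2-phenylchromane-6,8-diyl]diacetic acid
Conditions: NaClO2 (6 equiv), NaH2PO4 (6 equiv), 2-methyl-2-butene (30 equiv), t-BuOH–THF–H2O, 0 °C to rt
Reagents that add atoms: sodium chlorite, [Na+].[O-]Cl=O
Why: Pinnick oxidation, which works at mildly acidic buffered pH that aryl MOM ethers and the flavanone tolerate, and chlorination is not an issue because ring A has no free C–H and the alkene scavenges hypochlorous acid.

Step 8
Reactants: 11 2,2'-[(2S)-7-methoxy-5-(methoxymethoxy)-4-oxo-2-phenylchromane-6,8-diyl]diacetic acid; 12 N-hydroxyphthalimide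
Product: 13 bis(active ester) bis(1,3-dioxoisoindolin-2-yl) 2,2'-[(2S)-7-methoxy-5-(methoxymethoxy)-4-oxo-2-phenylchromane-6,8-diyl]diacetate
Conditions: 12 (2.3 equiv), N,N'-diisopropylcarbodiimide (2.4 equiv), DMAP (10 mol%), CH2Cl2, 0 °C to rt
Reagents that add atoms: N-hydroxyphthalimide (12), ON1C(=O)c2ccccc2C1=O
Why: Steglich-type carbodiimide esterification, routine for arylacetic acids, in which the O5 MOM ether removes the only internal nucleophile that could lactonise onto the activated C6 arm and the catalytic DMAP is too weak a base to disturb C2.

Step 9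
Reactants: 14 2-iodophenol
Product: 15 1-iodo-2-(methoxymethoxy)benzene
Conditions: MOMCl (1.3 equiv), K2CO3 (2 equiv), acetone, 0 °C to rt
Reagents that add atoms: chloromethyl methyl ether (MOMCl), COCCl
Why: Williamson-type O-alkylation (MOM protection) of an unhindered acidic phenol, which removes the proton that would otherwise quench organonickel intermediates.

Step 10
Reactants: 13 bis(1,3-dioxoisoindolin-2-yl) 2,2'-[(2S)-7-methoxy-5-(methoxymethoxy)-4-oxo-2-phenylchromane-6,8-diyl]diacetate; 15 1-iodo-2-(methoxymethoxy)benzene
Product: 18 tris-MOM flavanone (2S)-7-methoxy-5-(methoxymethoxy)-6,8-bis[2-(methoxymethoxy)benzyl]-2-phenylchroman-4-one, via C8-benzylated monoester 16 (not isolated), via C6-benzylated monoester 17 (not isolated)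
Conditions: NiCl2(dme) (20 mol%), 4,4'-di-tert-butyl-2,2'-bipyridine (24 mol%), 15 (5 equiv), n-Bu4NPF6 (0.1 M), DMA, undivided cell, RVC cathode, Zn anode, constant current (about 2.5 F per mol of ester group), 13 added slowly by syringe pump, rt, Ar
Reagents that add atoms: 1-iodo-2-(methoxymethoxy)benzene (15), COCOc1ccccc1I
Why: The cathode reduces the divalent nickel bipyridine complex to zerovalent nickel, which inserts into the C–I bond of 15 to give an aryl complex of divalent nickel, while low-valent nickel (or the cathode) passes one electron to a phthalimidyl ester, whose radical anion breaks up into CO2, phthalimide anion and a primary benzylic radical at the CH2 on C6 or C8; the aryl complex traps this radical, the trivalent nickel species so formed makes the CH2–aryl bond by reductive elimination, and the cycle then repeats on the remaining arm of 16 or 17. The closest known reaction type is the nickel-catalysed reductive decarboxylative cross-electrophile coupling of N-hydroxyphthalimide esters, arylacetic esters included, with aryl iodides, driven by a cathode or by zinc metal. No ring is closed and no stereocentre is created, so C2 is only a spectator. The step needs cross-coupling to beat radical dimerisation, hydrogen abstraction and biaryl formation, which is served by an excess of 15 that keeps nickel stored as the aryl complex (further stabilised by the ortho MOM oxygen), by slow addition of 13 and by a modest constant current. It also needs the C4 ketone to stay untouched, which the substrate secures because a trialkoxyaryl ketone without an internal hydrogen bond is reduced only well beyond the potentials of the nickel complex and the esters, and the charge passed is limited. Regiochemistry is not a variable, since the carboxyl groups mark C6 and C8 and the iodide marks the carbon ortho to each phenol oxygen, the O5 MOM ether rules out lactonisation of the C6 arm, and Zn2+ from the anode ties up phthalimide anion so that no base able to open ring C at O1–C2 builds up.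

Step 11
Reactants: 18 (2S)-7-methoxy-5-(methoxymethoxy)-6,8-bis[2-(methoxymethoxy)benzyl]-2-phenylchroman-4-one
Product: 19 7-methoxydichamanetin (2S)-5-hydroxy-6,8-bis(2-hydroxybenzyl)-7-methoxy-2-phenylchroman-4-one
Conditions: conc. aq. HCl (catalytic) in MeOH, 40 °C
Reagents that add atoms: none
Why: Acid-catalysed transacetalisation of the three aryl MOM ethers with methanol, a standard flavanone end-game in which formaldehyde is carried off as its dimethyl acetal and the mild acid should leave the O1–C2 bond (hence the (S) centre), the 7-OMe group and the diarylmethane bridges alone.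

Compound list
1 | 5,7-dihydroxy-4H-chromen-4-one | O=c1ccoc2cc(O)cc(O)c12 | starting material
2 | allyl bromide | C=CCBr | starting material
3 | 5,7-bis(allyloxy)-4H-chromen-4-one | O=c1ccoc2cc(OCC=C)cc(OCC=C)c12 | intermediate
4 | 6,8-diallyl-5,7-dihydroxy-4H-chromen-4-one | O=c1ccoc2c(CC=C)c(O)c(CC=C)c(O)c12 | intermediate
5 | 6,8-diallyl-5-hydroxy-7-methoxy-4H-chromen-4-one | O=c1ccoc2c(CC=C)c(OC)c(CC=C)c(O)c12 | intermediate
6 | 6,8-diallyl-7-methoxy-5-(methoxymethoxy)-4H-chromen-4-one | O=c1ccoc2c(CC=C)c(OC)c(CC=C)c(OCOC)c12 | intermediate
7 | phenylboronic acid | OB(O)c1ccccc1 | starting material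
8 | (2S)-6,8-diallyl-7-methoxy-5-(methoxymethoxy)-2-phenylchroman-4-one | COc1c(CC=C)c(OCOC)c2c(c1CC=C)O[C@H](c1ccccc1)CC2=O | intermediate
9 | (2S)-6,8-bis(2,3-dihydroxypropyl)-7-methoxy-5-(methoxymethoxy)-2-phenylchroman-4-one (carbinol epimers, not isolated) | COc1c(CC(O)CO)c(OCOC)c2c(c1CC(O)CO)O[C@H](c1ccccc1)CC2=O | intermediate
10 | 2,2'-[(2S)-7-methoxy-5-(methoxymethoxy)-4-oxo-2-phenylchromane-6,8-diyl]diacetaldehyde | COc1c(CC=O)c(OCOC)c2c(c1CC=O)O[C@H](c1ccccc1)CC2=O | intermediate
11 | 2,2'-[(2S)-7-methoxy-5-(methoxymethoxy)-4-oxo-2-phenylchromane-6,8-diyl]diacetic acid | COc1c(CC(=O)O)c(OCOC)c2c(c1CC(=O)O)O[C@H](c1ccccc1)CC2=O | intermediate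
12 | N-hydroxyphthalimide | ON1C(=O)c2ccccc2C1=O | starting material
13 | bis(1,3-dioxoisoindolin-2-yl) 2,2'-[(2S)-7-methoxy-5-(methoxymethoxy)-4-oxo-2-phenylchromane-6,8-diyl]diacetate | COc1c(CC(=O)ON2C(=O)c3ccccc3C2=O)c(OCOC)c2c(c1CC(=O)ON1C(=O)c3ccccc3C1=O)O[C@H](c1ccccc1)CC2=O | intermediate
14 | 2-iodophenol | Oc1ccccc1I | starting material
15 | 1-iodo-2-(methoxymethoxy)benzene | COCOc1ccccc1I | intermediate
16 | 1,3-dioxoisoindolin-2-yl 2-{(2S)-7-methoxy-5-(methoxymethoxy)-8-[2-(methoxymethoxy)benzyl]-4-oxo-2-phenylchroman-6-yl}acetate (not isolated) | COc1c(CC(=O)ON2C(=O)c3ccccc3C2=O)c(OCOC)c2c(c1Cc1ccccc1OCOC)O[C@H](c1ccccc1)CC2=O | intermediate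
17 | 1,3-dioxoisoindolin-2-yl 2-{(2S)-7-methoxy-5-(methoxymethoxy)-6-[2-(methoxymethoxy)benzyl]-4-oxo-2-phenylchroman-8-yl}acetate (not isolated) | COc1c(Cc2ccccc2OCOC)c(OCOC)c2c(c1CC(=O)ON1C(=O)c3ccccc3C1=O)O[C@H](c1ccccc1)CC2=O | intermediate
18 | (2S)-7-methoxy-5-(methoxymethoxy)-6,8-bis[2-(methoxymethoxy)benzyl]-2-phenylchroman-4-one | COc1c(Cc2ccccc2OCOC)c(OCOC)c2c(c1Cc1ccccc1OCOC)O[C@H](c1ccccc1)CC2=O | intermediate
19 | 7-methoxydichamanetin, (2S)-5-hydroxy-6,8-bis(2-hydroxybenzyl)-7-methoxy-2-phenylchroman-4-one | COc1c(Cc2ccccc2O)c(O)c2c(c1Cc1ccccc1O)O[C@H](c1ccccc1)CC2=O | target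

Total step count: 11. Longest linear sequence: 10 (steps 1 to 8, then 10 and 11); step 9 is a one-step side branch.

Steps most likely to fail

1. **Step 10.**
   - What may go wrong: the stabilised benzylic radicals may escape capture by nickel. That would lead to dimerisation or oligomerisation through the two arms, premature reduction of a radical to a methyl group, or stalling after the first arylation.
   - Fallback: the mode of activation is inverted, from reduction of an active ester to oxidation of a carboxylate. It sets out from diacid 11 and iodide 15 (step 8 is then not needed) and comes back to the route at 18.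
   - The reaction is dual photoredox and nickel catalysis with Ir[dF(CF3)ppy]2(dtbbpy)PF6, NiCl2(dme), 4,4'-di-tert-butyl-2,2'-bipyridine and Cs2CO3 (one equivalent per acid group) in DMF under blue light at room temperature. This decarboxylative arylation is known for arylacetic acids and aryl iodides.
   - Radical release is metered by the photon flux, no electrode surface is involved, and the base is consumed in forming the dicarboxylate. No compound outside the list is made (F0).

2. **Step 5.**
   - What may go wrong: poor facial selectivity or sluggish insertion at C2=C3 of this electron-rich, fully substituted chromone, or a second phenyl transfer to C4=O.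
   - Fallback: resolution takes the place of asymmetric C–C bond formation. It sets out from 6 and 7 and comes back at 8.
   - Ligand-free [Rh(OH)(cod)]2 in dioxane–water should give racemic 6,8-diallyl-7-methoxy-5-(methoxymethoxy)-2-phenylchroman-4-one F1.
   - Noyori-type asymmetric transfer hydrogenation follows, with Cp*RhCl[(R,R)-TsDPEN] and HCO2H–Et3N (5:2) in EtOAc, run as a kinetic resolution (a reaction type known for racemic flavanones).
   - It should reduce the (R)-ketone to (2R,4R)-6,8-diallyl-7-methoxy-5-(methoxymethoxy)-2-phenylchroman-4-ol F2 and leave the (S)-ketone 8, which is separated by chromatography. The isolated alkenes are inert to this catalyst.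

3. **Step 2.**
   - What may go wrong: incomplete migration of the second allyl group, thermal cyclisation of an o-allylphenol onto its own alkene, or decomposition at 200 °C.
   - Fallback: cross-coupling replaces the sigmatropic shifts. It sets out from 1 and comes back at 6, taking the place of steps 1 to 4.
   - N-Iodosuccinimide (2.1 equiv) in DMF should iodinate both free positions of ring A to give 5,7-dihydroxy-6,8-diiodo-4H-chromen-4-one F3.
   - MeI and K2CO3 in acetone should then give 5-hydroxy-6,8-diiodo-7-methoxy-4H-chromen-4-one F4.
   - NaH and MOMCl should give 6,8-diiodo-7-methoxy-5-(methoxymethoxy)-4H-chromen-4-one F5.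
   - A twofold Stille coupling with allyltributylstannane and Pd(PPh3)4 in DMF at 90 °C should deliver 6.

Further compounds
F0 | step 10 | none | none
F1 | step 5 | racemic 6,8-diallyl-7-methoxy-5-(methoxymethoxy)-2-phenylchroman-4-one | COc1c(CC=C)c(OCOC)c2c(c1CC=C)OC(c1ccccc1)CC2=O
F2 | step 5 | (2R,4R)-6,8-diallyl-7-methoxy-5-(methoxymethoxy)-2-phenylchroman-4-ol | COc1c(CC=C)c(OCOC)c2c(c1CC=C)O[C@@H](c1ccccc1)C[C@H]2O
F3 | step 2 | 5,7-dihydroxy-6,8-diiodo-4H-chromen-4-one | O=c1ccoc2c(I)c(O)c(I)c(O)c12
F4 | step 2 | 5-hydroxy-6,8-diiodo-7-methoxy-4H-chromen-4-one | O=c1ccoc2c(I)c(OC)c(I)c(O)c12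
F5 | step 2 | 6,8-diiodo-7-methoxy-5-(methoxymethoxy)-4H-chromen-4-one | O=c1ccoc2c(I)c(OC)c(I)c(OCOC)c12
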